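## Retrosynthetic overview

1. Glaucolide L 18 ⇐ 4,5-alkene 17: last-step epoxidation of the E-4,5-alkene, with the face set by the ring (costunolide → parthenolide logic).
2. 17 ⇐ acyclic enal/vinyl iodide 15: the C6–C7 bond (C1–C10 of farnesyl diphosphate) closes the ten-membered carbocycle by Ni/Cr vinylation. The C6 alkoxide then closes the 12,6-lactone and gives the 7(11)-en-13-ol butenolide directly.
3. 15 ⇐ γ-acyloxy ynoate 11 + formaldehyde 12: an iodo-aldol reaction installs C13–OH and the C7 nucleophile precursor in one step.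
4. 11 ⇐ aldehyde 8 + methyl propiolate 9 (C8); 8 ⇐ aldehyde 3 + (Z)-crotylboronate 4 (C1, C10); 3 ⇐ geranyl acetate 1.
5. Ring order: ten-membered carbocycle → butenolide (same flask) → epoxide.

Assumption: positions are given in germacrane numbering (C1–C15) and the target SMILES is read as (1S,4R,5R,6S,8S,10S); in 16 and 17 the same spatial arrangement at C6 is named R because C7 outranks the alkene carbon C5.

## Route

Step 1
Reactants: 1 geranyl acetate
Product: 3 (2E)-3-methyl-6-oxohex-2-en-1-yl acetate (C1 aldehyde, C6 acetate), via secondary ozonide 2 (not isolated)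
Conditions: O3 (1.0 equiv, Sudan Red 7B end-point), CH2Cl2, −78 °C; then Me2S, −78 °C → rt
Reagents that add atoms: ozone, O=[O+][O-]
Why: Selective ozonolysis (Criegee mechanism) of the electron-rich 6,7-alkene, because the 2,3-alkene is deactivated by the allylic acetate, so one equivalent of ozone removes only the isopropylidene end and leaves the E-alkene (later C4=C5) untouched.

Step 2
Reactants: 3 (2E)-3-methyl-6-oxohex-2-en-1-yl acetate; 4 (Z)-crotylboronic acid pinacol ester
Product: 6 (2E,6S,7S)-6-hydroxy-3,7-dimethylnona-2,8-dien-1-yl acetate (1S,10S in germacrane numbering), via pinacol borate ester 5 (not isolated)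
Conditions: 4 (1.3 equiv), (R)-TRIP (5 mol%), 4 Å MS, toluene, −30 °C; H2O work-up
Reagents that add atoms: 4 (Z)-crotylboronic acid pinacol ester, C/C=C\CB1OC(C)(C)C(C)(C)O1
Why: Chiral phosphoric acid-catalysed crotylboration through a closed chair transition state, in which the Z-crotylboronate gives the 1,10-syn adduct and (R)-TRIP directs addition to the Re face of the aldehyde, setting C1 (S) and C10 (S).

Step 3
Reactants: 6 (2E,6S,7S)-6-hydroxy-3,7-dimethylnona-2,8-dien-1-yl acetate
Product: 7 (2E,6S,7S)-3,7-dimethylnona-2,8-diene-1,6-diyl diacetate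
Conditions: Ac2O, pyridine, DMAP (cat.), CH2Cl2, 0 °C → rt
Reagents that add atoms: acetic anhydride, CC(=O)OC(C)=O
Why: DMAP-catalysed acetylation installs the final C1 acetate and protects this hydroxyl for the rest of the route without touching a stereocentre.

Step 4
Reactants: 7 (2E,6S,7S)-3,7-dimethylnona-2,8-diene-1,6-diyl diacetate
Product: 8 (2E,6S,7S)-3,7-dimethyl-9-oxonon-2-ene-1,6-diyl diacetate (C8 aldehyde)
Conditions: PdCl2(PhCN)2 (10 mol%), CuCl2·2H2O (10 mol%), AgNO2 (5 mol%), t-BuOH/MeNO2 15:1, O2 (1 atm), rt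
Reagents that add atoms: dioxygen, O=O
Why: Nitrite-modified, aldehyde-selective (anti-Markovnikov) Wacker oxidation of the monosubstituted alkene, favoured by the homoallylic acetate and the allylic branch, while the trisubstituted alkene is inert and C10 (β to the new aldehyde) cannot epimerise.

Step 5
Reactants: 8 (2E,6S,7S)-3,7-dimethyl-9-oxonon-2-ene-1,6-diyl diacetate; 9 methyl propiolate
Product: 10 methyl (4S,6S,7S,10E)-7,12-diacetoxy-4-hydroxy-6,10-dimethyldodec-10-en-2-ynoate (8S in germacrane numbering)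
Conditions: 9 (3 equiv), ZnMe2 (3 equiv), (R,R)-ProPhenol (20 mol%), Ph3P=O (40 mol%), toluene, 4 °C; H2O work-up
Reagents that add atoms: 9 methyl propiolate, C#CC(=O)OC
Why: Zn–ProPhenol-catalysed asymmetric alkynylation, in which reagent control (Re-face delivery of the zinc propiolate by the (R,R)-ligand) sets C8 (S) and overrides the weak 1,3-bias of C10.

Step 6
Reactants: 10 methyl (4S,6S,7S,10E)-7,12-diacetoxy-4-hydroxy-6,10-dimethyldodec-10-en-2-ynoate
Product: 11 methyl (4S,6S,7S,10E)-7,12-diacetoxy-6,10-dimethyl-4-(methacryloyloxy)dodec-10-en-2-ynoate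
Conditions: methacrylic anhydride (1.5 equiv), DMAP (10 mol%), pyridine, CH2Cl2, −10 → 0 °C
Reagents that add atoms: methacrylic anhydride, C=C(C)C(=O)OC(=O)C(C)=C
Why: DMAP-catalysed acylation puts on the final C8 methacrylate with retention at C8, and the low temperature avoids base-induced isomerisation of the γ-hydroxy ynoate.

Step 7
Reactants: 11 methyl (4S,6S,7S,10E)-7,12-diacetoxy-6,10-dimethyl-4-(methacryloyloxy)dodec-10-en-2-ynoate; 12 formaldehyde
Product: 13 methyl (2Z,4S,6S,7S,10E)-7,12-diacetoxy-2-(hydroxymethyl)-3-iodo-6,10-dimethyl-4-(methacryloyloxy)dodeca-2,10-dienoate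
Conditions: MgI2 (1.5 equiv), monomeric CH2O (5 equiv, from cracked paraformaldehyde), CH2Cl2, −20 → 0 °C; H2O work-up
Reagents that add atoms: magnesium iodide MgI2, [Mg+2].[I-].[I-]; 12 formaldehyde, C=O
Why: Three-component iodo-aldol (β-iodo Morita–Baylis–Hillman) reaction, in which iodide adds to C7 of the MgI2-activated ynoate and the β-iodoallenolate is trapped at C11 by formaldehyde trans to iodine (anti addition, as in NaI/AcOH hydroiodination of 2-ynoates), giving the Z-iodoenoate with I cis to CO2Me and C13 cis to C8.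

Step 8
Reactants: 13 methyl (2Z,4S,6S,7S,10E)-7,12-diacetoxy-2-(hydroxymethyl)-3-iodo-6,10-dimethyl-4-(methacryloyloxy)dodeca-2,10-dienoate
Product: 14 methyl (2Z,4S,6S,7S,10E)-7-acetoxy-12-hydroxy-2-(hydroxymethyl)-3-iodo-6,10-dimethyl-4-(methacryloyloxy)dodeca-2,10-dienoate
Conditions: immobilised Candida antarctica lipase B, pH 7 phosphate buffer/MTBE, 30 °C
Reagents that add atoms: none
Why: Lipase-catalysed chemoselective ester hydrolysis removes only the unhindered primary allylic acetate at C6, because the secondary acetate and methacrylate (each flanked by two large groups) and the hindered tetrasubstituted enoate do not fit the active site, and pH 7 avoids acyl migration.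

Step 9
Reactants: 14 methyl (2Z,4S,6S,7S,10E)-7-acetoxy-12-hydroxy-2-(hydroxymethyl)-3-iodo-6,10-dimethyl-4-(methacryloyloxy)dodeca-2,10-dienoate
Product: 15 methyl (2Z,4S,6S,7S,10E)-7-acetoxy-2-(hydroxymethyl)-3-iodo-6,10-dimethyl-4-(methacryloyloxy)-12-oxododeca-2,10-dienoate (C6 enal)
Conditions: activated MnO2 (15 equiv), CH2Cl2, rt
Reagents that add atoms: none
Why: MnO2 allylic oxidation converts the electron-rich allylic alcohol at C6 into the E-enal with retention of alkene geometry, while the C13 hydroxymethyl group on the electron-poor iodoenoate reacts much more slowly.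

Step 10
Reactants: 15 methyl (2Z,4S,6S,7S,10E)-7-acetoxy-2-(hydroxymethyl)-3-iodo-6,10-dimethyl-4-(methacryloyloxy)-12-oxododeca-2,10-dienoate
Product: 17 (1S,4E,6R,8S,10S)-1-acetoxy-13-hydroxy-8-(methacryloyloxy)germacra-4,7(11)-dien-12,6-olide (4,5-deepoxyglaucolide L), via seco hydroxy ester 16 (not isolated)
Conditions: CrCl2 (8 equiv), NiCl2 (2 mol%), degassed DMSO/THF 1:1, rt, syringe-pump addition of 15 (final 2 mM); H2O work-up
Reagents that add atoms: none
Why: Intramolecular Nozaki–Hiyama–Kishi reaction, in which the C7 vinylchromium adds to the C6 enal to close the ten-membered carbocycle and the chromium alkoxide then lactonises onto the cis CO2Me (the order germacrene acid → costunolide), with C6 set by addition to the Si face of the s-trans enal in the conformer that keeps the formyl H eclipsed with C4 (A1,3 strain with the C15 methyl) and the C8 acyloxy group outside the ring.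

Step 11
Reactants: 17 (1S,4E,6R,8S,10S)-1-acetoxy-13-hydroxy-8-(methacryloyloxy)germacra-4,7(11)-dien-12,6-olide
Product: 18 glaucolide L, (1S,4R,5R,6S,8S,10S)-1-acetoxy-4,5-epoxy-13-hydroxy-8-(methacryloyloxy)germacr-7(11)-en-12,6-olide
Conditions: mCPBA (1.1 equiv), CH2Cl2, 0 °C
Reagents that add atoms: mCPBA, OOC(=O)c1cccc(Cl)c1
Why: Prilezhaev epoxidation, in which mCPBA reacts only with the electron-rich trisubstituted 4,5-alkene (butenolide and methacrylate are electron-poor) and attacks the outer face of the E-alkene, syn to O6 with H6 eclipsing the alkene plane (A1,3 strain), giving the 4R,5R epoxide as in costunolide → parthenolide.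

## Compound list

1 | geranyl acetate, (2E)-3,7-dimethylocta-2,6-dien-1-yl acetate | CC(C)=CCC/C(C)=C/COC(C)=O | starting material
2 | secondary ozonide of 1, (2E)-5-(5,5-dimethyl-1,2,4-trioxolan-3-yl)-3-methylpent-2-en-1-yl acetate | CC1(C)OOC(CC/C(C)=C/COC(C)=O)O1 | intermediate
3 | (2E)-3-methyl-6-oxohex-2-en-1-yl acetate | O=CCC/C(C)=C/COC(C)=O | intermediate
4 | (Z)-crotylboronic acid pinacol ester | C/C=C\CB1OC(C)(C)C(C)(C)O1 | starting material
5 | pinacol borate ester of 6 | C=C[C@H](C)[C@@H](OB1OC(C)(C)C(C)(C)O1)CC/C(C)=C/COC(C)=O | intermediate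
6 | (2E,6S,7S)-6-hydroxy-3,7-dimethylnona-2,8-dien-1-yl acetate | C=C[C@H](C)[C@@H](O)CC/C(C)=C/COC(C)=O | intermediate
7 | (2E,6S,7S)-3,7-dimethylnona-2,8-diene-1,6-diyl diacetate | C=C[C@H](C)[C@@H](OC(C)=O)CC/C(C)=C/COC(C)=O | intermediate
8 | (2E,6S,7S)-3,7-dimethyl-9-oxonon-2-ene-1,6-diyl diacetate | O=CC[C@H](C)[C@@H](OC(C)=O)CC/C(C)=C/COC(C)=O | intermediate
9 | methyl propiolate | C#CC(=O)OC | starting material
10 | methyl (4S,6S,7S,10E)-7,12-diacetoxy-4-hydroxy-6,10-dimethyldodec-10-en-2-ynoate | COC(=O)C#C[C@@H](O)C[C@H](C)[C@@H](OC(C)=O)CC/C(C)=C/COC(C)=O | intermediate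
11 | methyl (4S,6S,7S,10E)-7,12-diacetoxy-6,10-dimethyl-4-(methacryloyloxy)dodec-10-en-2-ynoate | COC(=O)C#C[C@@H](OC(=O)C(C)=C)C[C@H](C)[C@@H](OC(C)=O)CC/C(C)=C/COC(C)=O | intermediate
12 | formaldehyde | C=O | starting material
13 | methyl (2Z,4S,6S,7S,10E)-7,12-diacetoxy-2-(hydroxymethyl)-3-iodo-6,10-dimethyl-4-(methacryloyloxy)dodeca-2,10-dienoate | COC(=O)/C(CO)=C(I)/[C@@H](OC(=O)C(C)=C)C[C@H](C)[C@@H](OC(C)=O)CC/C(C)=C/COC(C)=O | intermediate
14 | methyl (2Z,4S,6S,7S,10E)-7-acetoxy-12-hydroxy-2-(hydroxymethyl)-3-iodo-6,10-dimethyl-4-(methacryloyloxy)dodeca-2,10-dienoate | COC(=O)/C(CO)=C(I)/[C@@H](OC(=O)C(C)=C)C[C@H](C)[C@@H](OC(C)=O)CC/C(C)=C/CO | intermediate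
15 | methyl (2Z,4S,6S,7S,10E)-7-acetoxy-2-(hydroxymethyl)-3-iodo-6,10-dimethyl-4-(methacryloyloxy)-12-oxododeca-2,10-dienoate | COC(=O)/C(CO)=C(I)/[C@@H](OC(=O)C(C)=C)C[C@H](C)[C@@H](OC(C)=O)CC/C(C)=C/C=O | intermediate
16 | seco hydroxy ester, methyl (2E)-2-[(2R,3E,7S,8S,10S)-7-acetoxy-2-hydroxy-4,8-dimethyl-10-(methacryloyloxy)cyclodec-3-en-1-ylidene]-3-hydroxypropanoate | COC(=O)/C(CO)=C1/[C@@H](OC(=O)C(C)=C)C[C@H](C)[C@@H](OC(C)=O)CC/C(C)=C/[C@H]1O | intermediate
17 | (1S,4E,6R,8S,10S)-1-acetoxy-13-hydroxy-8-(methacryloyloxy)germacra-4,7(11)-dien-12,6-olide | C=C(C)C(=O)O[C@H]1C[C@H](C)[C@@H](OC(C)=O)CC/C(C)=C/[C@H]2OC(=O)C(CO)=C12 | intermediate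
18 | glaucolide L, (1S,4R,5R,6S,8S,10S)-1-acetoxy-4,5-epoxy-13-hydroxy-8-(methacryloyloxy)germacr-7(11)-en-12,6-olide | C=C(C)C(=O)O[C@H]1C[C@H](C)[C@@H](OC(C)=O)CC[C@@]2(C)O[C@@H]2[C@H]2OC(=O)C(CO)=C12 | target

## Step count and risks

Total step count: 11. Longest linear sequence: 11 steps, from geranyl acetate 1; compounds 4, 9 and 12 are bought.

The three steps most likely to fail:

Step 10 (Ni/Cr ring closure). The risks are slow closure of the ten-membered ring against oligomerisation, loss of the C8 acyloxy group from the vinylchromium (allene formation), and the wrong face at C6, which cannot be corrected once the lactone has formed. The fallback sets out from 15 and separates ring closure from the C6 stereocentre. Pinnick oxidation of the enal (NaClO2, NaH2PO4, 2-methyl-2-butene) gives the carboxylic acid F1. Treatment with (PyS)2 and PPh3 gives the S-2-pyridyl thioester F2. A Ni/Zr-mediated intramolecular ketone coupling (NiBr2(dtbbpy), Cp2ZrCl2, Zn, DMI/THF, high dilution) then forms the same C6–C7 bond and gives the macrocyclic 6-ketone F3 without creating a stereocentre. Reduction with (S)-Me-CBS and catecholborane, taking the tetrasubstituted C7 alkenyl as the large group, sets C6 by reagent control and gives the hydroxy ester 16, which lactonises; the fallback comes back to the route at 17.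

Step 7 (iodo-aldol). The internal γ-acyloxy ynoate is less reactive than a propiolate, the Z/E ratio at the tetrasubstituted alkene is not secured, and MgI2 may attack the allylic acetate.

Step 4 (aldehyde-selective Wacker oxidation). The risks are a methyl ketone by-product and interference of PdCl2(PhCN)2 with the allylic acetate. The fallback sets out from 7 and uses hydroboration in place of palladium. 9-BBN in THF reacts only with the monosubstituted alkene, and oxidation with NaBO3·4H2O gives the primary alcohol F4. Dess–Martin periodinane in CH2Cl2 then gives the aldehyde, and the fallback comes back to the route at 8.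

## Further compounds

F1 | step 10 | (2E,6S,7S,9S,10Z)-7-acetoxy-11-(hydroxymethyl)-10-iodo-12-methoxy-3,7... acid, i.e. the C6 carboxylic acid of 15 | COC(=O)/C(CO)=C(I)/[C@@H](OC(=O)C(C)=C)C[C@H](C)[C@@H](OC(C)=O)CC/C(C)=C/C(=O)O
F2 | step 10 | S-(pyridin-2-yl) thioester of F1 | COC(=O)/C(CO)=C(I)/[C@@H](OC(=O)C(C)=C)C[C@H](C)[C@@H](OC(C)=O)CC/C(C)=C/C(=O)Sc1ccccn1
F3 | step 10 | macrocyclic 6-ketone, methyl (2Z)-2-[(3E,7S,8S,10S)-7-acetoxy-4,8-dimethyl-10-(methacryloyloxy)-2-oxocyclodec-3-en-1-ylidene]-3-hydroxypropanoate | COC(=O)/C(CO)=C1/[C@@H](OC(=O)C(C)=C)C[C@H](C)[C@@H](OC(C)=O)CC/C(C)=C/C1=O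
F4 | step 4 | (2E,6S,7S)-9-hydroxy-3,7-dimethylnon-2-ene-1,6-diyl diacetate | OCC[C@H](C)[C@@H](OC(C)=O)CC/C(C)=C/COC(C)=O
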